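## Plan

1. Target numbering: O1, C2 (Ar), C3 (CH2OH), C4 (aroyl), C5 (CH2). Ar = 3,4,5-trimethoxyphenyl.
2. Cuts: first the Ar–C(=O) bond (aryl Grignard reagent plus a Weinreb amide at C4). C4 is then traced back to a geminal diester, and last the oxolane is cut at O1–C2 and C4–C5.
3. Enabling feature: in the oxolane ring C2 carries a cation-stabilising aryl group, C4 carries an anion-stabilising carbonyl group, and C5–O1 is a bare CH2–O link. C2–C3–C4 therefore maps onto a donor–acceptor cyclopropane and C5–O1 onto formaldehyde.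
4. Forward order: the cyclopropane is made first (enal plus bromomalonate) and is expanded to the oxolane, the only ring built for the target, by a formal (3+2) annulation. C4 is then trimmed to one carbonyl group and the second aryl group is attached.
5. Stereochemistry: C3 and the cyclopropane aryl centre come from (S)-diphenylprolinol silyl ether catalysis. C2 comes from inversion in the annulation (trans-cyclopropane to 2,3-cis-oxolane). C4 comes from thermodynamic equilibration of the ketone (3,4-trans).

Key step: step 4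

Remark: in the cyclopropanes C2 and C3 are the carbons that become C2 and C3 of the oxolane, and the diester carbon C1 becomes C4. The three intermediates between the dealkoxycarbonylation and the equilibration are carried as mixtures of C4 epimers, so C4 is left undefined in their SMILES. TBDPS = tert-butyldiphenylsilyl.

## Route

Step 1
Reactants: 1 (E)-3,4,5-trimethoxycinnamaldehyde; 2 diethyl bromomalonate
Product: 3 diethyl (2S,3R)-3-formyl-2-(3,4,5-trimethoxyphenyl)cyclopropane-1,1-dicarboxylate (Ar and CHO trans)
Conditions: (S)-2-[diphenyl(trimethylsilyloxy)methyl]pyrrolidine (20 mol%), 2,6-lutidine (1.1 equiv), CH2Cl2, 0 °C → rt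
Reagents that add atoms: none
Why: Michael-initiated ring closure under iminium–enamine organocatalysis: the bromomalonate adds to the β-carbon of the E, s-trans iminium ion on the face opposite the CPh2OTMS group, which sets the aryl-bearing carbon as S, and the resulting enamine displaces bromide in a 3-exo-tet closure that places the formyl group trans to Ar, which sets C3 as R.

Step 2
Reactants: 3 diethyl (2S,3R)-3-formyl-2-(3,4,5-trimethoxyphenyl)cyclopropane-1,1-dicarboxylate
Product: 4 diethyl (2S,3R)-3-(hydroxymethyl)-2-(3,4,5-trimethoxyphenyl)cyclopropane-1,1-dicarboxylate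
Conditions: NaBH4 (0.5 equiv), EtOH/CH2Cl2, −20 °C, short contact; aq. NH4Cl; crude product used at once
Reagents that add atoms: none
Why: Chemoselective borohydride reduction of an aldehyde beside esters touches no stereocentre, and the low temperature, short contact time and ethanol as the matching alcohol hold back lactonisation of the new hydroxyl group onto the cis ester and prevent transesterification.

Step 3
Reactants: 4 diethyl (2S,3R)-3-(hydroxymethyl)-2-(3,4,5-trimethoxyphenyl)cyclopropane-1,1-dicarboxylate
Product: 5 diethyl (2S,3R)-3-[(tert-butyldiphenylsilyl)oxymethyl]-2-(3,4,5-trimethoxyphenyl)cyclopropane-1,1-dicarboxylate (Ar and CH2OTBDPS trans)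
Conditions: TBDPSCl (1.1 equiv), imidazole (2.2 equiv), CH2Cl2, 0 °C → rt
Reagents that add atoms: tert-butyl(chloro)diphenylsilane, CC(C)(C)[Si](Cl)(c1ccccc1)c1ccccc1
Why: Imidazole-promoted silylation of a primary alcohol removes the lactonisation pathway for good and installs a bulky, weakly Lewis basic ether chosen to survive Sn(OTf)2, hot LiCl/DMSO and organomagnesium reagents.

Step 4
Reactants: 5 diethyl (2S,3R)-3-[(tert-butyldiphenylsilyl)oxymethyl]-2-(3,4,5-trimethoxyphenyl)cyclopropane-1,1-dicarboxylate; 6 formaldehyde (bought as paraformaldehyde, cracked to the monomer just before use)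
Product: 7 diethyl (2R,3R)-3-[(tert-butyldiphenylsilyl)oxymethyl]-2-(3,4,5-trimethoxyphenyl)oxolane-4,4-dicarboxylate (target numbering; Ar and CH2OTBDPS cis)
Conditions: 6 (5 equiv; paraformaldehyde cracked at 150 °C, dry gas led in N2 into CH2Cl2 at −78 °C), Sn(OTf)2 (10 mol%), CH2Cl2, −78 → −10 °C
Reagents that add atoms: none
Why: Sn(OTf)2 chelates the two ester carbonyl groups and stretches the benzylic C2–C4 bond into an intimate ion pair, the oxygen of formaldehyde attacks C2 anti to the departing malonate carbon (O1–C2), and the tin-bound malonate enolate then adds to the carbon of the O1=C5 oxocarbenium ion (C4–C5). The closest known reaction type is the Lewis-acid-catalysed formal (3+2) annulation of 2-arylcyclopropane-1,1-diesters with aldehydes, which is stereospecific with inversion at the donor carbon and accepts a 3-alkoxymethyl substituent; formaldehyde is the smallest and least nucleophilic aldehyde, so it is used in excess, and any polymer formed on the Lewis acid remains a reservoir of monomer. The oxolane closes by a 5-(enolexo)-endo-trig aldol-type attack on the oxocarbenium carbon, the mode common to these annulations. C2 is the only new stereocentre and is controlled by the backside displacement, which turns 2S of 5 into 2R of 7 and so converts the trans Ar/CH2OTBDPS pair into the cis pair, while C3 is untouched and C4 and C5 are not stereogenic. Cleavage of C2–C4 rather than C3–C4 is secured by the aryl group, the only substituent able to carry positive charge, and stereospecificity requires capture to be faster than ionisation to a free cation, which is favoured by the moderate donor strength of Ar (twisted 4-OMe, two inductively withdrawing meta-OMe groups), the low temperature and the mild Lewis acid. The hindered TBDPS ether should neither bind tin nor take part as a neighbouring group.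

Step 5
Reactants: 7 diethyl (2R,3R)-3-[(tert-butyldiphenylsilyl)oxymethyl]-2-(3,4,5-trimethoxyphenyl)oxolane-4,4-dicarboxylate
Product: 8 ethyl (2R,3R)-3-[(tert-butyldiphenylsilyl)oxymethyl]-2-(3,4,5-trimethoxyphenyl)oxolane-4-carboxylate (mixture of C4 epimers)
Conditions: LiCl (3 equiv), H2O (2 equiv), DMSO, 155 °C
Reagents that add atoms: none
Why: In the Krapcho dealkoxycarbonylation chloride dealkylates one ester of the geminal pair, CO2 is lost and water protonates the enolate, all in a nearly neutral medium that leaves the benzylic C2–O1 bond, C3 and the silyl ether alone, and the open C4 configuration is settled in step 9.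

Step 6
Reactants: 8 ethyl (2R,3R)-3-[(tert-butyldiphenylsilyl)oxymethyl]-2-(3,4,5-trimethoxyphenyl)oxolane-4-carboxylate
Product: 9 (2R,3R)-3-[(tert-butyldiphenylsilyl)oxymethyl]-N-methoxy-N-methyl-2-(3,4,5-trimethoxyphenyl)oxolane-4-carboxamide (mixture of C4 epimers)
Conditions: MeNH(OMe)·HCl (3 equiv), iPrMgCl (6 equiv), THF, −20 → 0 °C; aq. NH4Cl
Reagents that add atoms: N,O-dimethylhydroxylamine hydrochloride, CNOC.Cl
Why: Weinreb amide synthesis by aminolysis of the ester with the chloromagnesium amide of N,O-dimethylhydroxylamine does not involve C2 or C3, and any epimerisation at C4 is irrelevant at this stage.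

Step 7
Reactants: 10 5-bromo-1,2,3-trimethoxybenzene
Product: 11 3,4,5-trimethoxyphenylmagnesium bromide (titrated THF solution)
Conditions: Mg (1.2 equiv), I2 (one crystal), THF, reflux → rt
Reagents that add atoms: magnesium, [Mg]
Why: Grignard reagent formation by direct insertion of magnesium into an aryl bromide is routine for this electron-rich bromide in THF.

Step 8
Reactants: 9 (2R,3R)-3-[(tert-butyldiphenylsilyl)oxymethyl]-N-methoxy-N-methyl-2-(3,4,5-trimethoxyphenyl)oxolane-4-carboxamide; 11 3,4,5-trimethoxyphenylmagnesium bromide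
Product: 12 [(2R,3R)-3-[(tert-butyldiphenylsilyl)oxymethyl]-2-(3,4,5-trimethoxyphenyl)oxolan-4-yl](3,4,5-trimethoxyphenyl)methanone (mixture of C4 epimers)
Conditions: 11 (2 equiv), THF, 0 °C → rt; aq. NH4Cl
Reagents that add atoms: none
Why: In the Weinreb ketone synthesis the five-membered magnesium chelate of the tetrahedral adduct persists until the quench, so only one aryl group is delivered and no stereocentre other than the still labile C4 is at risk.

Step 9
Reactants: 12 [(2R,3R)-3-[(tert-butyldiphenylsilyl)oxymethyl]-2-(3,4,5-trimethoxyphenyl)oxolan-4-yl](3,4,5-trimethoxyphenyl)methanone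
Product: 13 [(2R,3R,4S)-3-[(tert-butyldiphenylsilyl)oxymethyl]-2-(3,4,5-trimethoxyphenyl)oxolan-4-yl](3,4,5-trimethoxyphenyl)methanone (2,3-cis, 3,4-trans)
Conditions: DBU (0.3 equiv), CH2Cl2, rt
Reagents that add atoms: none
Why: Base-catalysed keto–enol equilibration (thermodynamic epimerisation) should favour the 4S epimer strongly, because its aroyl group is trans to both CH2OTBDPS and Ar whereas the 4R epimer carries three contiguous cis substituents; loss of O1 by β-elimination is the reverse of a 5-endo-trig closure and stereoelectronically slow, and the silyl ether keeps the cis epimer from being trapped as a bicyclic hemiketal.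

Step 10
Reactants: 13 [(2R,3R,4S)-3-[(tert-butyldiphenylsilyl)oxymethyl]-2-(3,4,5-trimethoxyphenyl)oxolan-4-yl](3,4,5-trimethoxyphenyl)methanone
Product: 14 [(2R,3R,4S)-3-(hydroxymethyl)-2-(3,4,5-trimethoxyphenyl)oxolan-4-yl](3,4,5-trimethoxyphenyl)methanone (target; systematic locants 3S,4R,5R)
Conditions: TBAF/AcOH (1:1, 3 equiv), THF, 0 °C → rt
Reagents that add atoms: none
Why: Fluoride-induced desilylation buffered with acetic acid stays close to neutral, so neither C4 (base) nor the benzylic C2 (acid) should epimerise, and the trans-disposed CH2OH and aroyl groups cannot close to a hemiketal.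

## Compound list

1 | (E)-3,4,5-trimethoxycinnamaldehyde | O=C/C=C/c1cc(OC)c(OC)c(OC)c1 | starting material
2 | diethyl bromomalonate | CCOC(=O)C(Br)C(=O)OCC | starting material
3 | diethyl (2S,3R)-3-formyl-2-(3,4,5-trimethoxyphenyl)cyclopropane-1,1-dicarboxylate | CCOC(=O)C1(C(=O)OCC)[C@H](c2cc(OC)c(OC)c(OC)c2)[C@H]1C=O | intermediate
4 | diethyl (2S,3R)-3-(hydroxymethyl)-2-(3,4,5-trimethoxyphenyl)cyclopropane-1,1-dicarboxylate | CCOC(=O)C1(C(=O)OCC)[C@H](c2cc(OC)c(OC)c(OC)c2)[C@H]1CO | intermediate
5 | diethyl (2S,3R)-3-[(tert-butyldiphenylsilyl)oxymethyl]-2-(3,4,5-trimethoxyphenyl)cyclopropane-1,1-dicarboxylate | CCOC(=O)C1(C(=O)OCC)[C@H](c2cc(OC)c(OC)c(OC)c2)[C@H]1CO[Si](c2ccccc2)(c2ccccc2)C(C)(C)C | intermediate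
6 | formaldehyde (supplied as paraformaldehyde) | C=O | starting material
7 | diethyl (2R,3R)-3-[(tert-butyldiphenylsilyl)oxymethyl]-2-(3,4,5-trimethoxyphenyl)oxolane-4,4-dicarboxylate | CCOC(=O)C1(C(=O)OCC)CO[C@@H](c2cc(OC)c(OC)c(OC)c2)[C@H]1CO[Si](c2ccccc2)(c2ccccc2)C(C)(C)C | intermediate
8 | ethyl (2R,3R)-3-[(tert-butyldiphenylsilyl)oxymethyl]-2-(3,4,5-trimethoxyphenyl)oxolane-4-carboxylate, C4 epimers | CCOC(=O)C1CO[C@@H](c2cc(OC)c(OC)c(OC)c2)[C@H]1CO[Si](c2ccccc2)(c2ccccc2)C(C)(C)C | intermediate
9 | (2R,3R)-3-[(tert-butyldiphenylsilyl)oxymethyl]-N-methoxy-N-methyl-2-(3,4,5-trimethoxyphenyl)oxolane-4-carboxamide, C4 epimers | CON(C)C(=O)C1CO[C@@H](c2cc(OC)c(OC)c(OC)c2)[C@H]1CO[Si](c2ccccc2)(c2ccccc2)C(C)(C)C | intermediate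
10 | 5-bromo-1,2,3-trimethoxybenzene | COc1cc(Br)cc(OC)c1OC | starting material
11 | 3,4,5-trimethoxyphenylmagnesium bromide | COc1cc([Mg]Br)cc(OC)c1OC | intermediate
12 | [(2R,3R)-3-[(tert-butyldiphenylsilyl)oxymethyl]-2-(3,4,5-trimethoxyphenyl)oxolan-4-yl](3,4,5-trimethoxyphenyl)methanone, C4 epimers | COc1cc(C(=O)C2CO[C@@H](c3cc(OC)c(OC)c(OC)c3)[C@H]2CO[Si](c3ccccc3)(c3ccccc3)C(C)(C)C)cc(OC)c1OC | intermediate
13 | [(2R,3R,4S)-3-[(tert-butyldiphenylsilyl)oxymethyl]-2-(3,4,5-trimethoxyphenyl)oxolan-4-yl](3,4,5-trimethoxyphenyl)methanone | COc1cc(C(=O)[C@@H]2CO[C@@H](c3cc(OC)c(OC)c(OC)c3)[C@H]2CO[Si](c3ccccc3)(c3ccccc3)C(C)(C)C)cc(OC)c1OC | intermediate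
14 | [(2R,3R,4S)-3-(hydroxymethyl)-2-(3,4,5-trimethoxyphenyl)oxolan-4-yl](3,4,5-trimethoxyphenyl)methanone | COc1cc(C(=O)[C@@H]2CO[C@@H](c3cc(OC)c(OC)c(OC)c3)[C@H]2CO)cc(OC)c1OC | target

## Step count

Total step count: 10.
Longest linear sequence: 9 (steps 1–6 and 8–10, from 1). Step 7 is a one-step side branch.

## Steps most likely to fail

**Step 4.** Formaldehyde may oligomerise on the Lewis acid, and its oxygen is a weak nucleophile. Unimolecular pathways of the activated cyclopropane could then win:
- ionisation to a free benzylic cation, with erosion of the inversion;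
- trans/cis isomerisation of the three-membered ring;
- proton loss from C3 to an open-chain alkene;
- capture of the oxocarbenium carbon by the electron-rich arene.

The fallback sets out from 5 and returns at 7. It uses an aldehyde of proven reactivity whose substituent is removed afterwards. The annulation is run with commercial (E)-cinnamaldehyde, a much better oxygen nucleophile that should capture the ion pair at lower temperature. It should give diethyl (2R,3R,5R)-3-[(tert-butyldiphenylsilyl)oxymethyl]-5-[(E)-2-phenylethenyl]-2-(3,4,5-trimethoxyphenyl)oxolane-4,4-dicarboxylate F1. The 2,5-cis relationship is expected, but C5 is of no consequence. Lemieux–Johnson cleavage (OsO4 cat., NaIO4, 2,6-lutidine, dioxane/H2O) should give diethyl (2R,3R,5S)-3-[(tert-butyldiphenylsilyl)oxymethyl]-5-formyl-2-(3,4,5-trimethoxyphenyl)oxolane-4,4-dicarboxylate F2. Tsuji–Wilkinson decarbonylation with stoichiometric RhCl(PPh3)3 in hot toluene then replaces CHO by H and delivers 7. The alkylrhodium intermediate has no β-hydrogen, because C4 is quaternary and the other neighbour is O1.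

**Step 5.** Dealkylation of the two crowded ethyl esters on a quaternary carbon may be sluggish. That would force temperatures at which the silyl group is lost or general decomposition begins.

The fallback sets out from 7 and returns at 8. It splits the operation into hydrolysis and decarboxylation. Monosaponification (KOH, 1.1 equiv, EtOH/H2O, rt to 40 °C) should cleave the less hindered ester, the one trans to CH2OTBDPS. This gives (2R,3R,4R)-3-[(tert-butyldiphenylsilyl)oxymethyl]-4-(ethoxycarbonyl)-2-(3,4,5-trimethoxyphenyl)oxolane-4-carboxylic acid F3. This malonic half-acid loses CO2 on heating with Et3N in toluene at about 110 °C to give 8.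

**Step 9.** The enolate may open the ring by β-elimination of O1, or the equilibration of the hindered aryl ketone may stay incomplete.

The fallback sets out from 8 and returns at 13. It moves the equilibration to the aldehyde oxidation level, where neutral enamine catalysis is sufficient. Reduction with iBu2AlH (toluene, −78 °C) should give (2R,3R)-3-[(tert-butyldiphenylsilyl)oxymethyl]-2-(3,4,5-trimethoxyphenyl)oxolane-4-carbaldehyde F4 as a mixture of C4 epimers. Catalytic pyrrolidine/AcOH in CH2Cl2 equilibrates this mixture to (2R,3R,4S)-3-[(tert-butyldiphenylsilyl)oxymethyl]-2-(3,4,5-trimethoxyphenyl)oxolane-4-carbaldehyde F5. Addition of 11 (THF, −78 °C) gives [(2R,3R,4S)-3-[(tert-butyldiphenylsilyl)oxymethyl]-2-(3,4,5-trimethoxyphenyl)oxolan-4-yl](3,4,5-trimethoxyphenyl)methanol F6, with the carbinol centre unassigned. Oxidation with Dess–Martin periodinane buffered with NaHCO3 gives 13 without further exposure of C4 to base.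

## Further compounds

F1 | step 4 | diethyl (2R,3R,5R)-3-[(tert-butyldiphenylsilyl)oxymethyl]-5-[(E)-2-phenylethenyl]-2-(3,4,5-trimethoxyphenyl)oxolane-4,4-dicarboxylate | CCOC(=O)C1(C(=O)OCC)[C@@H](/C=C/c2ccccc2)O[C@@H](c2cc(OC)c(OC)c(OC)c2)[C@H]1CO[Si](c2ccccc2)(c2ccccc2)C(C)(C)C
F2 | step 4 | diethyl (2R,3R,5S)-3-[(tert-butyldiphenylsilyl)oxymethyl]-5-formyl-2-(3,4,5-trimethoxyphenyl)oxolane-4,4-dicarboxylate | CCOC(=O)C1(C(=O)OCC)[C@@H](C=O)O[C@@H](c2cc(OC)c(OC)c(OC)c2)[C@H]1CO[Si](c2ccccc2)(c2ccccc2)C(C)(C)C
F3 | step 5 | (2R,3R,4R)-3-[(tert-butyldiphenylsilyl)oxymethyl]-4-(ethoxycarbonyl)-2-(3,4,5-trimethoxyphenyl)oxolane-4-carboxylic acid | CCOC(=O)[C@@]1(C(=O)O)CO[C@@H](c2cc(OC)c(OC)c(OC)c2)[C@H]1CO[Si](c2ccccc2)(c2ccccc2)C(C)(C)C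
F4 | step 9 | (2R,3R)-3-[(tert-butyldiphenylsilyl)oxymethyl]-2-(3,4,5-trimethoxyphenyl)oxolane-4-carbaldehyde, C4 epimers | O=CC1CO[C@@H](c2cc(OC)c(OC)c(OC)c2)[C@H]1CO[Si](c2ccccc2)(c2ccccc2)C(C)(C)C
F5 | step 9 | (2R,3R,4S)-3-[(tert-butyldiphenylsilyl)oxymethyl]-2-(3,4,5-trimethoxyphenyl)oxolane-4-carbaldehyde | O=C[C@@H]1CO[C@@H](c2cc(OC)c(OC)c(OC)c2)[C@H]1CO[Si](c2ccccc2)(c2ccccc2)C(C)(C)C
F6 | step 9 | [(2R,3R,4S)-3-[(tert-butyldiphenylsilyl)oxymethyl]-2-(3,4,5-trimethoxyphenyl)oxolan-4-yl](3,4,5-trimethoxyphenyl)methanol, carbinol epimers | COc1cc(C(O)[C@@H]2CO[C@@H](c3cc(OC)c(OC)c(OC)c3)[C@H]2CO[Si](c3ccccc3)(c3ccccc3)C(C)(C)C)cc(OC)c1OC
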